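## Structural features

The target is a 9,9'-epoxylignan: one tetrahydrofuran ring (O, C9, C8, C8', C9') carrying side chains on two adjacent ring carbons. C8' bears a 4-hydroxy-3-methoxybenzyl group through C7'. C8 bears the secondary benzylic carbinol C7, whose aryl group is 4-hydroxy-3,5-dimethoxyphenyl. Three stereocentres stand in a row, C7 (S), C8 (R) and C8' (R), and the two ring substituents are trans. The fragile parts are the two free phenols and above all the C7 hydroxyl: it is benzylic and para to a phenolic oxygen, so acid can ionise it, which would epimerise C7 or let O7 close onto C9' to give the isomeric 7,9'-ether. The real difficulty is the absolute configuration at C8, a carbon with no functional group of its own, and its relation to the exocyclic centre C7. The key step exploits the fact that C8 lies between two ring carbons, C9 and C8', that are both CH2 groups as long as C8' is not yet benzylated, and that the ring oxygen sits on C9. Removing the oxygen between C9' and C9 leaves a cyclobutanone in which C8 is prochiral, so one group-selective oxygen insertion makes the ring, the O–C9 bond and the C8 stereocentre together. The carbonyl left at C9' then activates C8' for benzylation trans to C8.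

## Logic of the disconnections

**21 to 20.** The three O–Si bonds are the last to be cut. Both phenols and the C7 hydroxyl stay masked by one kind of group so that a single fluoride treatment ends the synthesis. The demand is a buffered fluoride source, so that the freed p-hydroxybenzylic alcohol does not ionise.

**20 to 18, through 19.** The ring O–C9' bond (equivalently O–C9) is cut. Both carbons are primary and no stereocentre is touched, so either hydroxyl of 18 may carry the leaving group and the same ether results. The demand is that O7 stays silylated and that no strong base is used, so the 7,9'-closure cannot compete.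

**18 to 17.** C9' is returned to the acyl oxidation level and re-joined to O9. The gain is an acidic C8'–H next to a carbonyl, which the following disconnection needs. The forward hydride reduction must leave the aryl silyl ethers alone.

**17 to 11 and 15.** The C8'–C7' bond is cut. This removes the whole guaiacyl half and one stereocentre, leaving 11 with only C7 and C8. The forward enolate alkylation must be a mono-alkylation that enters anti to the C8 substituent.

**15 to 14 to 13 to 12.** The C–Br bond, the benzylic C–H and the phenolic O–Si bond are cut in turn. These are routine functional-group changes on a cheap aromatic aldehyde; the only demand is that 15, a labile electron-rich halide, is made just before use.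

**11 to 10.** The O–C9 bond is cut, with ring contraction. This removes the ring oxygen and the C8 stereocentre in one stroke: in 10 the carbon C8 carries two identical CH2 arms. The forward oxygen insertion must choose one of the two arms under catalyst control and must leave C7, the arene and the silyl ethers intact.

**10 to 8, through 9.** The ring C=O is traced back to an exocyclic C=CH2. A four-membered ketone could not survive the organomagnesium step or the ketone hydrogenation that set up C7, so it is carried as an alkene and revealed last. A second way to 10, building the four-membered ring by ketene cycloaddition onto an allylic and benzylic silyl ether, was set aside: it exposes a doubly activated C7–O bond to zinc halide and needs a resolution that discards half the material. The forward cleavage must be neutral.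

**8 to 7 to 6.** The C7 O–Si bond and then the C7–H bond are cut. C7 is an aryl carbinol, so it is derived from the achiral ketone 6 by catalytic enantioselective hydrogenation and is never allylic at any stage. The demand is face selectivity and reduction of C=O without touching C=C.

**6 to 2 and 3, through 4 and 5.** The aryl–C7 bond is cut. Both halves are simple: a protected bromophenol and a commercial cyclobutane nitrile that already holds the masked ketone. A nitrile stops at the ketone oxidation level, so no over-addition is possible.

**2 to 1.** The phenolic O–Si bond is cut; the phenol must be masked before the organomagnesium step.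

## Other disconnections considered

**Alternative 1:** The cuts are C7–C8 and C8'–C7'. Forward, the 2-lithio derivative of the aryl dithiane A3 would add to C8 of the menthyloxybutenolide A2 anti to the acetal alkoxy group, and the resulting lactone enolate would be benzylated at C8' by 15 anti to the new C8 substituent, giving the adduct A1 in one flask.
- In favour: two C–C bonds and both ring stereocentres come from an inexpensive crystalline auxiliary, with relay of stereochemistry around the ring and no chiral catalyst to tune. On bond-forming economy and on the security of C8 it is the better of the two plans; the trans benzylation is the same event in both and is equal.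
- Against: C7 arrives as a dithioacetal. It must be unmasked in the presence of two electron-rich rings and the ketone then reduced with 1,2-induction from C8 alone, whose sense and level are uncertain. The acetal carbon C9 must also be reduced and the auxiliary removed before the ether can be closed, and a free C7 oxygen near an activated C9' invites 7,9'-closure.
- Comparison: the step count is about equal, and the mechanism is polar and substrate-controlled throughout. Structurally it is stronger at C8 and C8' and weaker at C7, which the chosen plan fixes first by a catalyst and never re-makes.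

**Alternative 2:** The cuts are C8–C9 and C8'–C9'. Forward, CsF would release the unsubstituted carbonyl ylide from the silylmethyl chloromethyl ether A6, and this 1,3-dipole would add across the E double bond of the enoyl imide A5, which carries an auxiliary of the appropriate hand, to give the tetrahydrofuranoyl imide A4.
- In favour: the tetrahydrofuran ring is formed directly at its final oxidation level, so no lactone reduction or etherification is needed; in this respect it is better than the chosen plan. The trans relation follows stereospecifically from the E alkene in a concerted cycloaddition, which is equal in reliability to the enolate alkylation.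
- Against: facial selectivity must come from an oxazolidinone imide without a chelating Lewis acid (incompatible with fluoride), so the imide rotamer is not locked. A5 is a γ-aryl crotonyl imide whose double bond can slip into conjugation with the arene under basic fluoride. Its aryl silyl ether is fluoride-labile, so the phenol protection would have to change. C7 would then be built by acyl substitution with 4 and a substrate-controlled ketone reduction.
- Comparison: it is shorter on paper and mechanistically elegant, but it has two uncertain stereochemical events (the face of the cycloaddition and C7) against one catalyst-controlled group selection in the chosen plan.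

**Alternative 3:** The cut is C8–C8'. Forward, Rh2(PTTL)4, its enantiomer chosen for the (3S,4R) product, would decompose the aroyl diazoacetate A8 and the carbenoid carbon C8 would insert into a C8'–H bond of the 3-arylpropyl ester (1,5-insertion), closing the aroyl lactone A7.
- In favour: the central bond between the two halves is made with both aryl groups already in place, and A8 needs only an esterification and a diazo transfer. On convergence and on step count up to the lactone it is the better plan. The trans relation is self-correcting because C8–H of A7 lies between two carbonyls.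
- Against: site selectivity is in doubt. The benzylic C7'–H (six-membered insertion) and the electron-rich guaiacyl ring (cyclopropanation and Buchner ring expansion) compete with the unactivated C8'–H. Enantiocontrol with acceptor/acceptor carbenoids is less secure than with simple diazoacetates. The lactone carbonyl ends up at C9, so full reduction gives hydroxyls at C7, C9 and C9' that must be told apart, with the benzylic 7,9'-closure being the easier one. C7 is again set late under substrate control.
- Comparison: it is stronger in convergence and weaker in chemoselectivity and in control of C7. Mechanistically it relies on a metal carbenoid discriminating among several reactive sites, whereas the chosen plan relies on a strained ketone that is by far the most reactive site in its molecule.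

Key step: step 6

Remark: lignan numbering is used for atoms (C7, C8, C9 on the 4-hydroxy-3,5-dimethoxyphenyl half; C7', C8', C9' on the 4-hydroxy-3-methoxyphenyl half) and every silyl group is tert-butyldimethylsilyl (TBS); in this numbering the target is (7S,8R,8'R), and the structures of 10 and 11 agree with it, so none needed correction.

## Route

Step 1
Reactants: 1 4-bromo-2,6-dimethoxyphenol
Product: 2 (4-bromo-2,6-dimethoxyphenoxy)(tert-butyl)dimethylsilane
Conditions: TBSCl, imidazole, DMF, rt
Reagents that add atoms: tert-butyldimethylsilyl chloride (TBSCl), CC(C)(C)[Si](C)(C)Cl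
Why: Standard O-silylation of a phenol; the silyl ether masks the acidic OH for the organomagnesium step and is the same group used on the other two hydroxyls, so one reagent removes all three at the end.

Step 2
Reactants: 2 (4-bromo-2,6-dimethoxyphenoxy)(tert-butyl)dimethylsilane; 3 3-methylidenecyclobutane-1-carbonitrile
Product: 6 [4-(tert-butyldimethylsilyloxy)-3,5-dimethoxyphenyl](3-methylidenecyclobutyl)methanone, via arylmagnesium bromide 4 (not isolated), via bromomagnesium ketimide 5 (not isolated)
Conditions: Mg turnings, LiCl, THF, 40 °C; then 3, CuBr·SMe2 (3 mol%), THF, 50 °C; then 1 M aq. HCl, 0 °C to rt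
Reagents that add atoms: water, O
Why: Grignard addition to a nitrile; the ketimide salt cannot add a second aryl group, and mild acid hydrolysis releases the ketone while the aryl silyl ether and the exocyclic alkene persist.

Step 3
Reactants: 6 [4-(tert-butyldimethylsilyloxy)-3,5-dimethoxyphenyl](3-methylidenecyclobutyl)methanone
Product: 7 (S)-[4-(tert-butyldimethylsilyloxy)-3,5-dimethoxyphenyl](3-methylidenecyclobutyl)methanol
Conditions: RuH(BH4)[(R)-xylbinap][(R,R)-dpen] (0.2 mol%), H2 (8 atm), i-PrOH, 30 °C
Reagents that add atoms: none
Why: Noyori asymmetric hydrogenation of an aryl alkyl ketone by a diphosphine/diamine ruthenium hydride (outer-sphere hydride and proton transfer); the (R)/(R,R) catalyst, the antipode that gives (S)-1-arylalkanols, should deliver hydride to the Re face and set C7 as S, while the base-free catalyst spares the aryl silyl ether and does not reduce the C=C bond.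

Step 4
Reactants: 7 (S)-[4-(tert-butyldimethylsilyloxy)-3,5-dimethoxyphenyl](3-methylidenecyclobutyl)methanol
Product: 8 tert-butyl{(S)-[4-(tert-butyldimethylsilyloxy)-3,5-dimethoxyphenyl](3-methylidenecyclobutyl)methoxy}dimethylsilane
Conditions: TBSCl, imidazole, DMAP (cat.), DMF, 35 °C
Reagents that add atoms: tert-butyldimethylsilyl chloride (TBSCl), CC(C)(C)[Si](C)(C)Cl
Why: Silylation of the secondary benzylic alcohol under basic, non-ionising conditions, so C7 keeps its configuration; the ether later blocks hemiketal formation, translactonisation to the 7,9'-olide and 7,9'-ether closure.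

Step 5
Reactants: 8 tert-butyl{(S)-[4-(tert-butyldimethylsilyloxy)-3,5-dimethoxyphenyl](3-methylidenecyclobutyl)methoxy}dimethylsilane
Product: 10 3-{(S)-(tert-butyldimethylsilyloxy)[4-(tert-butyldimethylsilyloxy)-3,5-dimethoxyphenyl]methyl}cyclobutan-1-one, via glycol 9 (not isolated)
Conditions: OsO4 (2 mol%), NaIO4 (4 equiv), 2,6-lutidine, dioxane–H2O (3:1), rt
Reagents that add atoms: osmium tetroxide (catalytic, regenerated by periodate), O=[Os](=O)(=O)=O; sodium periodate, [Na+].[O-]I(=O)(=O)=O
Why: Lemieux–Johnson oxidative cleavage of the 1,1-disubstituted alkene through the glycol; the medium is neutral and buffered, so the silyl ethers and the electron-rich ring are left alone and C7 is untouched.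

Step 6
Reactants: 10 3-{(S)-(tert-butyldimethylsilyloxy)[4-(tert-butyldimethylsilyloxy)-3,5-dimethoxyphenyl]methyl}cyclobutan-1-one
Product: 11 (4R)-4-{(S)-(tert-butyldimethylsilyloxy)[4-(tert-butyldimethylsilyloxy)-3,5-dimethoxyphenyl]methyl}dihydrofuran-2(3H)-one
Conditions: Sc(OTf)3 (10 mol%), chiral N,N'-dioxide ligand (pipecolic-acid-derived bis(2,6-diisopropylanilide), 10 mol%), m-CPBA (1.3 equiv), EtOAc, −20 °C
Reagents that add atoms: 3-chloroperoxybenzoic acid (m-CPBA), OOC(=O)c1cccc(Cl)c1
Why: Sc(OTf)3 held in the chiral N,N'-dioxide pocket activates the strained carbonyl, m-CPBA adds to give the Criegee adduct, and the ring CH2 anti-periplanar to the O–O bond shifts from C9' to oxygen as the carboxylate leaves. The closest known reaction type is the catalytic enantioselective Baeyer–Villiger desymmetrisation of prochiral 3-substituted cyclobutanones to β-substituted γ-butyrolactones. The lactone ring is not closed by a cyclisation: it arises by ring enlargement, oxygen being inserted into the C9'–C9 bond of the four-membered ring (O–C9 formed, C9'–C9 broken). The new stereocentre C8 is created by group selection: migration of the pro-R methylene of ring carbon 3 gives (4R), and the ligand makes this choice, the antipode used being the one whose preference coincides with the small intrinsic bias of the freely rotating C7 substituent. C7 takes no part and keeps its configuration, and no bond to C8 itself changes. Chemoselectivity rests on ring strain: the cyclobutanone should react at −20 °C, where the silyl ethers and the trioxygenated arene are expected to survive. Because 10 is a single enantiomer, migration of the wrong methylene (or any (R)-carbinol carried from step 3) would appear as a diastereomer of 11 that chromatography can remove.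

Step 7
Reactants: 12 vanillin (4-hydroxy-3-methoxybenzaldehyde)
Product: 13 4-(tert-butyldimethylsilyloxy)-3-methoxybenzaldehyde
Conditions: TBSCl, imidazole, CH2Cl2, rt
Reagents that add atoms: tert-butyldimethylsilyl chloride (TBSCl), CC(C)(C)[Si](C)(C)Cl
Why: Standard phenol silylation; the same silyl group as in 11 keeps the final deprotection to one operation.

Step 8
Reactants: 13 4-(tert-butyldimethylsilyloxy)-3-methoxybenzaldehyde
Product: 14 [4-(tert-butyldimethylsilyloxy)-3-methoxyphenyl]methanol
Conditions: NaBH4, MeOH, 0 °C
Reagents that add atoms: none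
Why: Borohydride reduction of an aromatic aldehyde; short exposure at 0 °C leaves the aryl silyl ether in place.

Step 9
Reactants: 14 [4-(tert-butyldimethylsilyloxy)-3-methoxyphenyl]methanol
Product: 15 [4-(bromomethyl)-2-methoxyphenoxy](tert-butyl)dimethylsilane
Conditions: CBr4, PPh3, CH2Cl2, 0 °C; used at once
Reagents that add atoms: carbon tetrabromide, BrC(Br)(Br)Br
Why: Appel bromination under neutral conditions, which suits an acid-sensitive electron-rich benzylic system; the bromide is filtered through silica and used fresh.

Step 10
Reactants: 11 (4R)-4-{(S)-(tert-butyldimethylsilyloxy)[4-(tert-butyldimethylsilyloxy)-3,5-dimethoxyphenyl]methyl}dihydrofuran-2(3H)-one; 15 [4-(bromomethyl)-2-methoxyphenoxy](tert-butyl)dimethylsilane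
Product: 17 (3R,4R)-3-[4-(tert-butyldimethylsilyloxy)-3-methoxybenzyl]-4-{(S)-(tert-butyldimethylsilyloxy)[4-(tert-butyldimethylsilyloxy)-3,5-dimethoxyphenyl]methyl}dihydrofuran-2(3H)-one, via lithium enolate 16 (not isolated)
Conditions: LiN(i-Pr)2 (1.1 equiv), THF, −78 °C; then 15 (1.2 equiv), −78 to −40 °C
Reagents that add atoms: none
Why: Alkylation of a γ-butyrolactone enolate; the bulky C8 substituent shields one face of the planar enolate, so the benzyl group should enter anti and set C8' as R (trans), the usual outcome for β-substituted butyrolactones, and the β-carbon carries no leaving group, so elimination is not a concern.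

Step 11
Reactants: 17 (3R,4R)-3-[4-(tert-butyldimethylsilyloxy)-3-methoxybenzyl]-4-{(S)-(tert-butyldimethylsilyloxy)[4-(tert-butyldimethylsilyloxy)-3,5-dimethoxyphenyl]methyl}dihydrofuran-2(3H)-one
Product: 18 (2R,3R)-2-[4-(tert-butyldimethylsilyloxy)-3-methoxybenzyl]-3-{(S)-(tert-butyldimethylsilyloxy)[4-(tert-butyldimethylsilyloxy)-3,5-dimethoxyphenyl]methyl}butane-1,4-diol
Conditions: LiAlH4, THF, 0 °C, short reaction time
Reagents that add atoms: none
Why: Hydride reduction of the lactone to the 1,4-diol; no stereocentre is involved, and at 0 °C the aryl and alkyl silyl ethers should persist.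

Step 12
Reactants: 18 (2R,3R)-2-[4-(tert-butyldimethylsilyloxy)-3-methoxybenzyl]-3-{(S)-(tert-butyldimethylsilyloxy)[4-(tert-butyldimethylsilyloxy)-3,5-dimethoxyphenyl]methyl}butane-1,4-diol
Product: 20 (3R,4R)-3-[4-(tert-butyldimethylsilyloxy)-3-methoxybenzyl]-4-{(S)-(tert-butyldimethylsilyloxy)[4-(tert-butyldimethylsilyloxy)-3,5-dimethoxyphenyl]methyl}tetrahydrofuran, via monotosylate 19 (not isolated)
Conditions: TsCl (1.1 equiv), pyridine, DMAP (cat.), CH2Cl2, 0 °C to rt, then 40 °C
Reagents that add atoms: none
Why: Mono-sulfonylation of the less hindered primary hydroxyl (at C9') followed by 5-exo-tet displacement by the other primary hydroxyl; the regioisomeric monotosylate closes to the same ether, no stereocentre is touched, and the silylated O7 cannot compete.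

Step 13
Reactants: 20 (3R,4R)-3-[4-(tert-butyldimethylsilyloxy)-3-methoxybenzyl]-4-{(S)-(tert-butyldimethylsilyloxy)[4-(tert-butyldimethylsilyloxy)-3,5-dimethoxyphenyl]methyl}tetrahydrofuran
Product: 21 (S)-[(3R,4R)-4-(4-hydroxy-3-methoxybenzyl)tetrahydrofuran-3-yl](4-hydroxy-3,5-dimethoxyphenyl)methanol
Conditions: Bu4NF (4 equiv), AcOH (4 equiv), THF, 0 °C to rt
Reagents that add atoms: none
Why: Fluoride cleavage of the two aryl silyl ethers and the secondary benzylic silyl ether in one operation; acetic acid buffers the phenoxide so that the p-hydroxybenzylic alcohol is not driven towards a quinone methide, and no stereocentre is affected.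

## Compound list

1 | 4-bromo-2,6-dimethoxyphenol | COc1cc(Br)cc(OC)c1O | starting material
2 | (4-bromo-2,6-dimethoxyphenoxy)(tert-butyl)dimethylsilane | COc1cc(Br)cc(OC)c1O[Si](C)(C)C(C)(C)C | intermediate
3 | 3-methylidenecyclobutane-1-carbonitrile | C=C1CC(C#N)C1 | starting material
4 | [4-(tert-butyldimethylsilyloxy)-3,5-dimethoxyphenyl]magnesium bromide | COc1cc([Mg]Br)cc(OC)c1O[Si](C)(C)C(C)(C)C | intermediate (not isolated)
5 | N-bromomagnesio ketimine of 6 | C=C1CC(C1)C(=N[Mg]Br)c1cc(OC)c(O[Si](C)(C)C(C)(C)C)c(OC)c1 | intermediate (not isolated)
6 | [4-(tert-butyldimethylsilyloxy)-3,5-dimethoxyphenyl](3-methylidenecyclobutyl)methanone | C=C1CC(C1)C(=O)c1cc(OC)c(O[Si](C)(C)C(C)(C)C)c(OC)c1 | intermediate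
7 | (S)-[4-(tert-butyldimethylsilyloxy)-3,5-dimethoxyphenyl](3-methylidenecyclobutyl)methanol | C=C1CC(C1)[C@H](O)c1cc(OC)c(O[Si](C)(C)C(C)(C)C)c(OC)c1 | intermediate
8 | tert-butyl{(S)-[4-(tert-butyldimethylsilyloxy)-3,5-dimethoxyphenyl](3-methylidenecyclobutyl)methoxy}dimethylsilane | C=C1CC(C1)[C@H](O[Si](C)(C)C(C)(C)C)c1cc(OC)c(O[Si](C)(C)C(C)(C)C)c(OC)c1 | intermediate
9 | 1-(hydroxymethyl)-3-{(S)-(tert-butyldimethylsilyloxy)[4-(tert-butyldimethylsilyloxy)-3,5-dimethoxyphenyl]methyl}cyclobutan-1-ol (cis/trans mixture at the ring) | OCC1(O)CC(C1)[C@H](O[Si](C)(C)C(C)(C)C)c1cc(OC)c(O[Si](C)(C)C(C)(C)C)c(OC)c1 | intermediate (not isolated)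
10 | 3-{(S)-(tert-butyldimethylsilyloxy)[4-(tert-butyldimethylsilyloxy)-3,5-dimethoxyphenyl]methyl}cyclobutan-1-one | O=C1CC(C1)[C@H](O[Si](C)(C)C(C)(C)C)c1cc(OC)c(O[Si](C)(C)C(C)(C)C)c(OC)c1 | intermediate
11 | (4R)-4-{(S)-(tert-butyldimethylsilyloxy)[4-(tert-butyldimethylsilyloxy)-3,5-dimethoxyphenyl]methyl}dihydrofuran-2(3H)-one | O=C1C[C@H](CO1)[C@H](O[Si](C)(C)C(C)(C)C)c1cc(OC)c(O[Si](C)(C)C(C)(C)C)c(OC)c1 | intermediate
12 | vanillin (4-hydroxy-3-methoxybenzaldehyde) | COc1cc(C=O)ccc1O | starting material
13 | 4-(tert-butyldimethylsilyloxy)-3-methoxybenzaldehyde | COc1cc(C=O)ccc1O[Si](C)(C)C(C)(C)C | intermediate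
14 | [4-(tert-butyldimethylsilyloxy)-3-methoxyphenyl]methanol | COc1cc(CO)ccc1O[Si](C)(C)C(C)(C)C | intermediate
15 | [4-(bromomethyl)-2-methoxyphenoxy](tert-butyl)dimethylsilane | COc1cc(CBr)ccc1O[Si](C)(C)C(C)(C)C | intermediate
16 | lithium enolate of 11 (lithium 4,5-dihydrofuran-2-olate, ring carbon 4 as in 11) | [Li]OC1=C[C@H](CO1)[C@H](O[Si](C)(C)C(C)(C)C)c1cc(OC)c(O[Si](C)(C)C(C)(C)C)c(OC)c1 | intermediate (not isolated)
17 | (3R,4R)-3-[4-(tert-butyldimethylsilyloxy)-3-methoxybenzyl]-4-{(S)-(tert-butyldimethylsilyloxy)[4-(tert-butyldimethylsilyloxy)-3,5-dimethoxyphenyl]methyl}dihydrofuran-2(3H)-one | COc1cc(C[C@H]2C(=O)OC[C@@H]2[C@H](O[Si](C)(C)C(C)(C)C)c2cc(OC)c(O[Si](C)(C)C(C)(C)C)c(OC)c2)ccc1O[Si](C)(C)C(C)(C)C | intermediate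
18 | (2R,3R)-2-[4-(tert-butyldimethylsilyloxy)-3-methoxybenzyl]-3-{(S)-(tert-butyldimethylsilyloxy)[4-(tert-butyldimethylsilyloxy)-3,5-dimethoxyphenyl]methyl}butane-1,4-diol | COc1cc(C[C@@H](CO)[C@H](CO)[C@H](O[Si](C)(C)C(C)(C)C)c2cc(OC)c(O[Si](C)(C)C(C)(C)C)c(OC)c2)ccc1O[Si](C)(C)C(C)(C)C | intermediate
19 | (2R,3R)-2-[4-(tert-butyldimethylsilyloxy)-3-methoxybenzyl]-3-{(S)-(tert-butyldimethylsilyloxy)[4-(tert-butyldimethylsilyloxy)-3,5-dimethoxyphenyl]methyl}-4-hydroxybutyl 4-methylbenzenesulfonate (major regioisomer) | COc1cc(C[C@@H](COS(=O)(=O)c2ccc(C)cc2)[C@H](CO)[C@H](O[Si](C)(C)C(C)(C)C)c2cc(OC)c(O[Si](C)(C)C(C)(C)C)c(OC)c2)ccc1O[Si](C)(C)C(C)(C)C | intermediate (not isolated)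
20 | (3R,4R)-3-[4-(tert-butyldimethylsilyloxy)-3-methoxybenzyl]-4-{(S)-(tert-butyldimethylsilyloxy)[4-(tert-butyldimethylsilyloxy)-3,5-dimethoxyphenyl]methyl}tetrahydrofuran | COc1cc(C[C@H]2COC[C@@H]2[C@H](O[Si](C)(C)C(C)(C)C)c2cc(OC)c(O[Si](C)(C)C(C)(C)C)c(OC)c2)ccc1O[Si](C)(C)C(C)(C)C | intermediate
21 | (S)-[(3R,4R)-4-(4-hydroxy-3-methoxybenzyl)tetrahydrofuran-3-yl](4-hydroxy-3,5-dimethoxyphenyl)methanol | COc1cc(C[C@H]2COC[C@@H]2[C@H](O)c2cc(OC)c(O)c(OC)c2)ccc1O | target

## Step count and least certain steps

Total steps: 13. Longest linear sequence: 10 steps (steps 1 to 6 and 10 to 13); steps 7 to 9 form the three-step side arm.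

**Step 6 (key step).** The most likely failure is insufficient discrimination between the two ring methylenes, because the C8 substituent is a branched silyloxy(aryl)methyl group, not the plain aryl or alkyl group for which such catalysts are tuned. A second possibility is Lewis-acid ionisation of the benzylic silyl ether. The fallback replaces oxygen insertion by group-selective deprotonation and sets out from 10. A chiral lithium amide, C2-symmetric LiN[CH(Me)Ph]2 (whichever enantiomer removes a proton from the pro-R methylene), with Et3SiCl present at −100 °C in THF, would give the triethylsilyl enol ether F1. Ozonolysis of F1 (O3, CH2Cl2–MeOH, −78 °C) with NaBH4 work-up would give the hydroxy acid F2, which lactonises on mild acidification and returns to the route at 11.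

**Step 2.** Proton transfer from the α-position of 3 to the hindered, electron-rich aryl Grignard reagent may compete with addition to the nitrile and return the de-brominated arene. The fallback sets out from 3. Alkaline hydrolysis (NaOH, aq. EtOH, reflux) would give 3-methylidenecyclobutane-1-carboxylic acid F3, and activation with 1,1'-carbonyldiimidazole and reaction with MeNHOMe·HCl would give the N-methoxy-N-methylamide F4. Addition of 4 (from 2) in a Weinreb ketone synthesis then returns to the route at 6.

**Step 3.** Facial discrimination may be incomplete, because the α-branched cyclobutyl group is closer in size to the aryl group than the methyl of the usual substrates. A modest shortfall is tolerable, since the wrong C7 enantiomer becomes a separable diastereomer at 11. If the shortfall is large, the fallback sets out from 6. NaBH4 would give the racemic alcohol F5, and esterification with (S)-2-methoxy-2-phenylacetic acid (DCC, DMAP) would give two diastereomeric esters. The ester of the (S)-carbinol F6 would be separated by chromatography or crystallisation and cleaved with LiAlH4 (THF, 0 °C), returning to the route at 7.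

**Step 10.** Decomposition of the labile electron-rich benzylic bromide may outpace C-alkylation of the hindered enolate, and proton exchange between product and enolate may erode the trans selectivity. The fallback uses a stable aldehyde as the electrophile and sets out from 11 (as 16) and 13. Aldol addition would give the trans aldol adduct F7 as a mixture at the new carbinol carbon. MsCl/Et3N followed by DBU would dehydrate it to the (E)-arylidene lactone F8. Hydrogenation (H2, Pd/C, EtOAc) should add hydrogen anti to the C8 substituent and give mainly the cis lactone F9. Equilibration at C8' with DBU then leads to the more stable trans isomer, returning to the route at 17.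

**Step 12.** Double sulfonylation may compete with ring closure, or the C7 silyl group may migrate to O9 under base, which would free O7 for the wrong (7,9') closure. The fallback sets out from 18: a Mitsunobu cyclodehydration (PPh3, diisopropyl azodicarboxylate, THF, 0 °C to rt) activates one primary hydroxyl as an alkoxyphosphonium ion under neutral conditions and returns directly to the route at 20 without a new isolated compound.

## Further compounds

F1 | step 6 | triethyl{[(3R)-3-{(S)-(tert-butyldimethylsilyloxy)[4-(tert-butyldimethylsilyloxy)-3,5-dimethoxyphenyl]methyl}cyclobut-1-en-1-yl]oxy}silane | CC[Si](CC)(CC)OC1=C[C@@H](C1)[C@H](O[Si](C)(C)C(C)(C)C)c1cc(OC)c(O[Si](C)(C)C(C)(C)C)c(OC)c1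
F2 | step 6 | (3R)-4-hydroxy-3-{(S)-(tert-butyldimethylsilyloxy)[4-(tert-butyldimethylsilyloxy)-3,5-dimethoxyphenyl]methyl}butanoic acid | OC[C@@H](CC(=O)O)[C@H](O[Si](C)(C)C(C)(C)C)c1cc(OC)c(O[Si](C)(C)C(C)(C)C)c(OC)c1
F3 | step 2 | 3-methylidenecyclobutane-1-carboxylic acid | C=C1CC(C(=O)O)C1
F4 | step 2 | N-methoxy-N-methyl-3-methylidenecyclobutane-1-carboxamide | C=C1CC(C1)C(=O)N(C)OC
F5 | step 3 | racemic [4-(tert-butyldimethylsilyloxy)-3,5-dimethoxyphenyl](3-methylidenecyclobutyl)methanol | C=C1CC(C1)C(O)c1cc(OC)c(O[Si](C)(C)C(C)(C)C)c(OC)c1
F6 | step 3 | (S)-[4-(tert-butyldimethylsilyloxy)-3,5-dimethoxyphenyl](3-methylidenecyclobutyl)methyl (S)-2-methoxy-2-phenylacetate | C=C1CC(C1)[C@H](OC(=O)[C@@H](OC)c1ccccc1)c1cc(OC)c(O[Si](C)(C)C(C)(C)C)c(OC)c1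
F7 | step 10 | (3S,4R)-3-{[4-(tert-butyldimethylsilyloxy)-3-methoxyphenyl](hydroxy)methyl}-4-{(S)-(tert-butyldimethylsilyloxy)[4-(tert-butyldimethylsilyloxy)-3,5-dimethoxyphenyl]methyl}dihydrofuran-2(3H)-one (both carbinol epimers) | COc1cc(C(O)[C@H]2C(=O)OC[C@@H]2[C@H](O[Si](C)(C)C(C)(C)C)c2cc(OC)c(O[Si](C)(C)C(C)(C)C)c(OC)c2)ccc1O[Si](C)(C)C(C)(C)C
F8 | step 10 | (4R)-3-[(E)-4-(tert-butyldimethylsilyloxy)-3-methoxybenzylidene]-4-{(S)-(tert-butyldimethylsilyloxy)[4-(tert-butyldimethylsilyloxy)-3,5-dimethoxyphenyl]methyl}dihydrofuran-2(3H)-one | COc1cc(/C=C2/C(=O)OC[C@@H]2[C@H](O[Si](C)(C)C(C)(C)C)c2cc(OC)c(O[Si](C)(C)C(C)(C)C)c(OC)c2)ccc1O[Si](C)(C)C(C)(C)C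
F9 | step 10 | (3S,4R)-3-[4-(tert-butyldimethylsilyloxy)-3-methoxybenzyl]-4-{(S)-(tert-butyldimethylsilyloxy)[4-(tert-butyldimethylsilyloxy)-3,5-dimethoxyphenyl]methyl}dihydrofuran-2(3H)-one (cis) | COc1cc(C[C@@H]2C(=O)OC[C@@H]2[C@H](O[Si](C)(C)C(C)(C)C)c2cc(OC)c(O[Si](C)(C)C(C)(C)C)c(OC)c2)ccc1O[Si](C)(C)C(C)(C)C
F0 | step 12 | none | none
A1 | alternative 1 | (3R,4R,5R)-3-[4-(tert-butyldimethylsilyloxy)-3-methoxybenzyl]-4-{2-[4-(tert-butyldimethylsilyloxy)-3,5-dimethoxyphenyl]-1,3-dithian-2-yl}-5-[(1R,2S,5R)-menthyloxy]dihydrofuran-2(3H)-one | O=C1O[C@@H](O[C@H]2[C@H](C(C)C)CC[C@@H](C)C2)[C@H](C2(SCCCS2)c2cc(OC)c(O[Si](C)(C)C(C)(C)C)c(OC)c2)[C@H]1Cc1ccc(O[Si](C)(C)C(C)(C)C)c(OC)c1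
A2 | alternative 1 | (5R)-5-[(1R,2S,5R)-menthyloxy]furan-2(5H)-one | O=C1O[C@@H](O[C@H]2[C@H](C(C)C)CC[C@@H](C)C2)C=C1
A3 | alternative 1 | 2-[4-(tert-butyldimethylsilyloxy)-3,5-dimethoxyphenyl]-1,3-dithiane | COc1cc(C2SCCCS2)cc(OC)c1O[Si](C)(C)C(C)(C)C
A4 | alternative 2 | 4-benzyl-3-{[(3R,4R)-4-(4-tert-butyldimethylsilyloxy-3-methoxybenzyl)tetrahydrofuran-3-yl]carbonyl}oxazolidin-2-one | O=C1OCC(Cc2ccccc2)N1C(=O)[C@H]1COC[C@@H]1Cc1ccc(O[Si](C)(C)C(C)(C)C)c(OC)c1
A5 | alternative 2 | 4-benzyl-3-[(E)-4-(4-tert-butyldimethylsilyloxy-3-methoxyphenyl)but-2-enoyl]oxazolidin-2-one (one enantiomer; the structures of A4 and A5 do not show the hand of the auxiliary) | O=C1OCC(Cc2ccccc2)N1C(=O)/C=C/Cc1ccc(O[Si](C)(C)C(C)(C)C)c(OC)c1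
A6 | alternative 2 | chloromethyl (trimethylsilyl)methyl ether | C[Si](C)(C)COCCl
A7 | alternative 3 | (3S,4R)-3-[4-(tert-butyldimethylsilyloxy)-3,5-dimethoxybenzoyl]-4-[4-(tert-butyldimethylsilyloxy)-3-methoxybenzyl]dihydrofuran-2(3H)-one | O=C1OC[C@H](Cc2ccc(O[Si](C)(C)C(C)(C)C)c(OC)c2)[C@H]1C(=O)c1cc(OC)c(O[Si](C)(C)C(C)(C)C)c(OC)c1
A8 | alternative 3 | 3-[4-(tert-butyldimethylsilyloxy)-3-methoxyphenyl]propyl 2-diazo-3-[4-(tert-butyldimethylsilyloxy)-3,5-dimethoxyphenyl]-3-oxopropanoate | COc1cc(CCCOC(=O)C(=[N+]=[N-])C(=O)c2cc(OC)c(O[Si](C)(C)C(C)(C)C)c(OC)c2)ccc1O[Si](C)(C)C(C)(C)C
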